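**Retrosynthetic overview**

- The target is read as the (2R,3R,4R) 2,3-cis-3,4-trans 4-arylflavan-3-ol. The C4–aryl bond is cut last (Friedel–Crafts capture of a C4 benzylic cation by piceatannol, trans to 3-OH). The C3–OH comes from a C3=C4 enol formate by cis-hydrogenation anti to the C2 aryl, and the enol formate from a C3 formyl group by Baeyer–Villiger oxidation.
- Ring C (the pyran) is disconnected at O1–C2 and C3–C4 into a salicylaldehyde (ring A) and a cinnamaldehyde (ring B, C2, C3). One aminocatalytic domino oxa-Michael/aldol condensation forms both bonds and sets C2.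
- Enabling feature: O1 and C4 are ortho substituents of ring A (on C8a and C4a). As phenol and formyl group they are a 1,4 nucleophile/electrophile pair that matches the electrophilic Cβ (C2) and, after O-addition, the nucleophilic Cα (C3) of the enal. The enal carbon on C3 is a temporary activating group, later exchanged for the C3 oxygen.
- Ring order: rings A, B and both stilbene rings are bought; ring C is the only ring formed (step 3). Stereochemistry is relayed C2 (catalyst) → C3 (hydrogenation) → C4 (Friedel–Crafts).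

Key step: step 3

Remark: C2 aryl and C3 OH are cis and the C4 aryl is trans to both; (E)-4-hydroxycinnamaldehyde and piceatannol are taken as purchasable.

**Step 1**
Reactants: 1 2,4-dihydroxybenzaldehyde
Product: 2 2-hydroxy-4-[(triisopropylsilyl)oxy]benzaldehyde
Conditions: TIPSCl (1.05 equiv), imidazole, CH2Cl2, 0 °C
Reagents that add atoms: chlorotriisopropylsilane (TIPSCl), CC(C)[Si](Cl)(C(C)C)C(C)C
Why: Chemoselective O-silylation, in which the 2-OH is held in a hydrogen bond to the formyl oxygen and is the more hindered phenol, so the 4-OH should react first.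

**Step 2**
Reactants: 3 (E)-4-hydroxycinnamaldehyde
Product: 4 (2E)-3-{4-[(triisopropylsilyl)oxy]phenyl}prop-2-enal
Conditions: TIPSCl, imidazole, DMF, rt
Reagents that add atoms: chlorotriisopropylsilane (TIPSCl), CC(C)[Si](Cl)(C(C)C)C(C)C
Why: Standard silylation of the only hydroxyl group, which leaves the E-enal untouched.

**Step 3**
Reactants: 2 2-hydroxy-4-[(triisopropylsilyl)oxy]benzaldehyde; 4 (2E)-3-{4-[(triisopropylsilyl)oxy]phenyl}prop-2-enal
Product: 5 (2R)-7-[(triisopropylsilyl)oxy]-2-{4-[(triisopropylsilyl)oxy]phenyl}-2H-chromene-3-carbaldehyde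
Conditions: (S)-α,α-diphenylprolinol trimethylsilyl ether (20 mol %), 2-nitrobenzoic acid (20 mol %), 4 Å molecular sieves, toluene, rt, dark
Reagents that add atoms: none
Why: The secondary amine condenses with enal 4 to the E-iminium ion, the free 2-OH of 2 adds to its β-carbon (oxa-Michael, O1–C2), the resulting enamine attacks the ortho formyl carbon (aldol, C3–C4), and E1cB loss of water with hydrolysis releases 5 and the catalyst. This is the aminocatalytic domino oxa-Michael/aldol condensation of salicylaldehydes with cinnamaldehydes, a known route to 2-aryl-2H-chromene-3-carbaldehydes. Ring C closes in the aldol event as a 6-(enolexo)-exo-trig cyclisation, the O1–C2 bond having been formed intermolecularly just before. The only stereocentre, C2, is set by the catalyst: the diphenyl(silyloxy)methyl group of the (S)-pyrrolidine shields the Re face of the β-carbon of the s-trans E-iminium ion, so O1 should add to the Si face, which corresponds to (R). The step needs 1,4- instead of 1,2-addition of the phenol, one enantioface and no reversal of the oxa-Michael step; the ortho placement of O1 and C4 on ring A makes the aldol intramolecular, dehydration to the conjugated enal drains the reversible adduct, and the masked 4-OH leaves O1 as the only phenol that can add.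

**Step 4**
Reactants: 5 (2R)-7-[(triisopropylsilyl)oxy]-2-{4-[(triisopropylsilyl)oxy]phenyl}-2H-chromene-3-carbaldehyde
Product: 6 (2R)-7-[(triisopropylsilyl)oxy]-2-{4-[(triisopropylsilyl)oxy]phenyl}-2H-chromen-3-yl formate
Conditions: mCPBA (1.1 equiv), CH2Cl2, 0 °C
Reagents that add atoms: 3-chloroperoxybenzoic acid (mCPBA), OOC(=O)c1cccc(Cl)c1
Why: Baeyer–Villiger (Dakin-type) oxidation of the α,β-unsaturated aldehyde, in which the electron-rich alkenyl carbon C3 (β to the 7-silyloxyaryl ring) should migrate in preference to hydrogen, turning the C3–CHO bond into C3–O with C2 untouched.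

**Step 5**
Reactants: 6 (2R)-7-[(triisopropylsilyl)oxy]-2-{4-[(triisopropylsilyl)oxy]phenyl}-2H-chromen-3-yl formate
Product: 8 (2R,3R)-7-[(triisopropylsilyl)oxy]-2-{4-[(triisopropylsilyl)oxy]phenyl}-3,4-dihydro-2H-chromen-3-ol, via 3-O-formate 7 (not isolated)
Conditions: H2 (1 atm), Pd/C, EtOAc, rt; then KHCO3 (cat.), MeOH, 0 °C
Reagents that add atoms: none
Why: Heterogeneous syn-hydrogenation of the C3=C4 enol ester from the face opposite the pseudoaxial C2 aryl group puts H on C3 anti to the aryl and so the C3 oxygen cis to it (the cis-selective hydrogenation of flav-3-en-3-ol derivatives), and bicarbonate methanolysis then removes the formate without touching the aryl silyl ethers.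

**Step 6**
Reactants: 8 (2R,3R)-7-[(triisopropylsilyl)oxy]-2-{4-[(triisopropylsilyl)oxy]phenyl}-3,4-dihydro-2H-chromen-3-ol
Product: 9 (2R,3R,4S)-4-(2-ethoxyethoxy)-7-[(triisopropylsilyl)oxy]-2-{4-[(triisopropylsilyl)oxy]phenyl}-3,4-dihydro-2H-chromen-3-ol
Conditions: DDQ (1.5 equiv), 2-ethoxyethanol (5 equiv), CH2Cl2, rt
Reagents that add atoms: 2-ethoxyethanol, CCOCCO
Why: DDQ abstracts hydride from the benzylic C4–H (cation stabilised by O1 ortho and the 7-silyloxy group para) and the alcohol traps the cation trans to the 3-OH, a known benzylic oxidation of flavan-3-ols in which C2–H, activated only through ring B and an aryloxy oxygen, should react more slowly.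

**Step 7**
Reactants: 9 (2R,3R,4S)-4-(2-ethoxyethoxy)-7-[(triisopropylsilyl)oxy]-2-{4-[(triisopropylsilyl)oxy]phenyl}-3,4-dihydro-2H-chromen-3-ol; 10 piceatannol
Product: 11 (2R,3R,4R)-4-{2-[(E)-2-(3,4-dihydroxyphenyl)ethenyl]-4,6-dihydroxyphenyl}-7-[(triisopropylsilyl)oxy]-2-{4-[(triisopropylsilyl)oxy]phenyl}-3,4-dihydro-2H-chromen-3-ol
Conditions: 10 (3 equiv), BF3·OEt2 (0.2 equiv), THF–CH2Cl2, −20 °C → rt, dark
Reagents that add atoms: none
Why: The Lewis acid ionises the C4 ether to the flavan-4-yl cation, which is captured in a Friedel–Crafts alkylation by the stilbene carbon ortho to the styryl group and para to a hydroxyl, and attack anti to the axial 3-OH of the 2,3-cis half-chair sets C4 as 3,4-trans (4R), as in condensations of flavan-4-yl cations with phloroglucinol-type and hydroxystilbene nucleophiles.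

**Step 8**
Reactants: 11 (2R,3R,4R)-4-{2-[(E)-2-(3,4-dihydroxyphenyl)ethenyl]-4,6-dihydroxyphenyl}-7-[(triisopropylsilyl)oxy]-2-{4-[(triisopropylsilyl)oxy]phenyl}-3,4-dihydro-2H-chromen-3-ol
Product: 12 CNP0170061.2, (2R,3R,4R)-4-{2-[(E)-2-(3,4-dihydroxyphenyl)ethenyl]-4,6-dihydroxyphenyl}-2-(4-hydroxyphenyl)-3,4-dihydro-2H-chromene-3,7-diol
Conditions: Bu4NF (2.5 equiv), AcOH (2.5 equiv), THF, 0 °C, argon, dark
Reagents that add atoms: none
Why: Fluoride cleavage of the two aryl silyl ethers, with acetic acid keeping the liberated phenols protonated so that the catechol and stilbene units are not oxidised and no quinone methide forms.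

**Compound list**

1 | 2,4-dihydroxybenzaldehyde | O=Cc1ccc(O)cc1O | starting material
2 | 2-hydroxy-4-[(triisopropylsilyl)oxy]benzaldehyde | O=Cc1ccc(O[Si](C(C)C)(C(C)C)C(C)C)cc1O | intermediate
3 | (E)-4-hydroxycinnamaldehyde | O=C/C=C/c1ccc(O)cc1 | starting material
4 | (2E)-3-{4-[(triisopropylsilyl)oxy]phenyl}prop-2-enal | O=C/C=C/c1ccc(O[Si](C(C)C)(C(C)C)C(C)C)cc1 | intermediate
5 | (2R)-7-[(triisopropylsilyl)oxy]-2-{4-[(triisopropylsilyl)oxy]phenyl}-2H-chromene-3-carbaldehyde | CC(C)[Si](Oc1ccc([C@H]2Oc3cc(O[Si](C(C)C)(C(C)C)C(C)C)ccc3C=C2C=O)cc1)(C(C)C)C(C)C | intermediate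
6 | (2R)-7-[(triisopropylsilyl)oxy]-2-{4-[(triisopropylsilyl)oxy]phenyl}-2H-chromen-3-yl formate | CC(C)[Si](Oc1ccc([C@H]2Oc3cc(O[Si](C(C)C)(C(C)C)C(C)C)ccc3C=C2OC=O)cc1)(C(C)C)C(C)C | intermediate
7 | (2R,3R)-7-[(triisopropylsilyl)oxy]-2-{4-[(triisopropylsilyl)oxy]phenyl}-3,4-dihydro-2H-chromen-3-yl formate | CC(C)[Si](Oc1ccc([C@H]2Oc3cc(O[Si](C(C)C)(C(C)C)C(C)C)ccc3C[C@H]2OC=O)cc1)(C(C)C)C(C)C | intermediate
8 | (2R,3R)-7-[(triisopropylsilyl)oxy]-2-{4-[(triisopropylsilyl)oxy]phenyl}-3,4-dihydro-2H-chromen-3-ol | CC(C)[Si](Oc1ccc([C@H]2Oc3cc(O[Si](C(C)C)(C(C)C)C(C)C)ccc3C[C@H]2O)cc1)(C(C)C)C(C)C | intermediate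
9 | (2R,3R,4S)-4-(2-ethoxyethoxy)-7-[(triisopropylsilyl)oxy]-2-{4-[(triisopropylsilyl)oxy]phenyl}-3,4-dihydro-2H-chromen-3-ol | CC(C)[Si](Oc1ccc([C@H]2Oc3cc(O[Si](C(C)C)(C(C)C)C(C)C)ccc3[C@H](OCCOCC)[C@H]2O)cc1)(C(C)C)C(C)C | intermediate
10 | piceatannol, 4-[(E)-2-(3,5-dihydroxyphenyl)ethenyl]benzene-1,2-diol | Oc1cc(O)cc(/C=C/c2ccc(O)c(O)c2)c1 | starting material
11 | (2R,3R,4R)-4-{2-[(E)-2-(3,4-dihydroxyphenyl)ethenyl]-4,6-dihydroxyphenyl}-7-[(triisopropylsilyl)oxy]-2-{4-[(triisopropylsilyl)oxy]phenyl}-3,4-dihydro-2H-chromen-3-ol | CC(C)[Si](Oc1ccc([C@H]2Oc3cc(O[Si](C(C)C)(C(C)C)C(C)C)ccc3[C@H](c3c(O)cc(O)cc3/C=C/c3ccc(O)c(O)c3)[C@H]2O)cc1)(C(C)C)C(C)C | intermediate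
12 | CNP0170061.2, (2R,3R,4R)-4-{2-[(E)-2-(3,4-dihydroxyphenyl)ethenyl]-4,6-dihydroxyphenyl}-2-(4-hydroxyphenyl)-3,4-dihydro-2H-chromene-3,7-diol | Oc1ccc([C@H]2Oc3cc(O)ccc3[C@H](c3c(O)cc(O)cc3/C=C/c3ccc(O)c(O)c3)[C@H]2O)cc1 | target

**Step count**

Total steps: 8. Longest linear sequence: 7 steps (steps 1, 3, 4, 5, 6, 7, 8, from 2,4-dihydroxybenzaldehyde).

**Steps most likely to fail**

Step 4 (Baeyer–Villiger oxidation of the enal). What may go wrong: migration of hydrogen instead of the alkenyl carbon (giving the carboxylic acid), and further oxidation of the electron-rich enol formate by the peracid. The fallback sets out from 5 and comes back at 8, so it also replaces step 5; the formyl carbon would be excised through nitrogen instead of oxygen. Pinnick oxidation (NaClO2, NaH2PO4, 2-methyl-2-butene, t-BuOH/H2O) should give the 2H-chromene-3-carboxylic acid F1. Diphenylphosphoryl azide and Et3N in toluene should give the acyl azide F2, which on warming to 80 °C should rearrange (Curtius) to the vinyl isocyanate F3. Brief hydrolysis with dilute aqueous HCl in THF should give the flavan-3-one F4 through the enamine. LiBH(s-Bu)3 in THF at −78 °C should then attack the ketone from the equatorial direction and give the axial, 2,3-cis alcohol 8. F4 would be kept cold and used at once, because its C2–H is enolisable.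

Step 7 (Friedel–Crafts coupling). What may go wrong: loss of site control on the stilbene (attack through the carbon between the two hydroxyls or through the olefin), and self-condensation through ring A once the Lewis acid has ionised C4 in an organic solvent. The fallback sets out from 9 and comes back at 12: deprotection first, coupling last, under protic conditions with both partners unprotected. Bu4NF/AcOH (THF, 0 °C) should give the free 4-(2-ethoxyethoxy)flavan-3,4',7-triol F5. F5 and an excess of 10 in dilute aqueous HCl/dioxane at room temperature should condense directly to 12. The free 7-OH lets the C4 ether ionise under very mild acid (quinone-methide-like cation); under such conditions hydroxystilbenes react through the carbon ortho to the styryl group and the new bond forms trans to the 3-OH.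

Step 3 (key step). What may go wrong: slow turnover with two electron-rich partners, and erosion of enantiomeric purity by reversal of the oxa-Michael addition. The fallback sets out from 2 and 4 and comes back at 8: the ring would be built without enantiocontrol and the enantiomers separated at the alcohol stage. The same domino condensation with pyrrolidine/benzoic acid should give 5 together with its enantiomer, the (2S)-aldehyde F6. Steps 4 and 5 unchanged would carry the pair through the (2S)-enol formate F7 and the (2S,3S)-formate F8 to 8 and the (2S,3S)-alcohol F9. Esterification with (S)-2-methoxy-2-phenylacetic acid (DCC, DMAP, CH2Cl2) should give the diastereomeric esters, the (2R,3R)-ester F10 and the (2S,3S)-ester F11, separable by chromatography or crystallisation. K2CO3 in MeOH should release 8 from F10.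

**Further compounds**

F1 | step 4 | (2R)-7-[(triisopropylsilyl)oxy]-2-{4-[(triisopropylsilyl)oxy]phenyl}-2H-chromene-3-carboxylic acid | CC(C)[Si](Oc1ccc([C@H]2Oc3cc(O[Si](C(C)C)(C(C)C)C(C)C)ccc3C=C2C(=O)O)cc1)(C(C)C)C(C)C
F2 | step 4 | (2R)-7-[(triisopropylsilyl)oxy]-2-{4-[(triisopropylsilyl)oxy]phenyl}-2H-chromene-3-carbonyl azide | CC(C)[Si](Oc1ccc([C@H]2Oc3cc(O[Si](C(C)C)(C(C)C)C(C)C)ccc3C=C2C(=O)N=[N+]=[N-])cc1)(C(C)C)C(C)C
F3 | step 4 | (2R)-3-isocyanato-7-[(triisopropylsilyl)oxy]-2-{4-[(triisopropylsilyl)oxy]phenyl}-2H-chromene | CC(C)[Si](Oc1ccc([C@H]2Oc3cc(O[Si](C(C)C)(C(C)C)C(C)C)ccc3C=C2N=C=O)cc1)(C(C)C)C(C)C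
F4 | step 4 | (2R)-7-[(triisopropylsilyl)oxy]-2-{4-[(triisopropylsilyl)oxy]phenyl}-2H-chromen-3(4H)-one | CC(C)[Si](Oc1ccc([C@H]2Oc3cc(O[Si](C(C)C)(C(C)C)C(C)C)ccc3CC2=O)cc1)(C(C)C)C(C)C
F5 | step 7 | (2R,3R,4S)-4-(2-ethoxyethoxy)-2-(4-hydroxyphenyl)-3,4-dihydro-2H-chromene-3,7-diol | Oc1ccc([C@H]2Oc3cc(O)ccc3[C@H](OCCOCC)[C@H]2O)cc1
F6 | step 3 | (2S)-7-[(triisopropylsilyl)oxy]-2-{4-[(triisopropylsilyl)oxy]phenyl}-2H-chromene-3-carbaldehyde | CC(C)[Si](Oc1ccc([C@@H]2Oc3cc(O[Si](C(C)C)(C(C)C)C(C)C)ccc3C=C2C=O)cc1)(C(C)C)C(C)C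
F7 | step 3 | (2S)-7-[(triisopropylsilyl)oxy]-2-{4-[(triisopropylsilyl)oxy]phenyl}-2H-chromen-3-yl formate | CC(C)[Si](Oc1ccc([C@@H]2Oc3cc(O[Si](C(C)C)(C(C)C)C(C)C)ccc3C=C2OC=O)cc1)(C(C)C)C(C)C
F8 | step 3 | (2S,3S)-7-[(triisopropylsilyl)oxy]-2-{4-[(triisopropylsilyl)oxy]phenyl}-3,4-dihydro-2H-chromen-3-yl formate | CC(C)[Si](Oc1ccc([C@@H]2Oc3cc(O[Si](C(C)C)(C(C)C)C(C)C)ccc3C[C@@H]2OC=O)cc1)(C(C)C)C(C)C
F9 | step 3 | (2S,3S)-7-[(triisopropylsilyl)oxy]-2-{4-[(triisopropylsilyl)oxy]phenyl}-3,4-dihydro-2H-chromen-3-ol | CC(C)[Si](Oc1ccc([C@@H]2Oc3cc(O[Si](C(C)C)(C(C)C)C(C)C)ccc3C[C@@H]2O)cc1)(C(C)C)C(C)C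
F10 | step 3 | (2R,3R)-7-[(triisopropylsilyl)oxy]-2-{4-[(triisopropylsilyl)oxy]phenyl}-3,4-dihydro-2H-chromen-3-yl (2S)-2-methoxy-2-phenylacetate | CC(C)[Si](Oc1ccc([C@H]2Oc3cc(O[Si](C(C)C)(C(C)C)C(C)C)ccc3C[C@H]2OC(=O)[C@@H](OC)c2ccccc2)cc1)(C(C)C)C(C)C
F11 | step 3 | (2S,3S)-7-[(triisopropylsilyl)oxy]-2-{4-[(triisopropylsilyl)oxy]phenyl}-3,4-dihydro-2H-chromen-3-yl (2S)-2-methoxy-2-phenylacetate | CC(C)[Si](Oc1ccc([C@@H]2Oc3cc(O[Si](C(C)C)(C(C)C)C(C)C)ccc3C[C@@H]2OC(=O)[C@@H](OC)c2ccccc2)cc1)(C(C)C)C(C)C
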